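**Retrosynthetic overview**
- Skeleton locants: C1 (C–OH), C2 (ArCH next to it), O3, C4, C5 (CH), C6 (ArCH), O7, C8; ring A = C1‑C2‑O3‑C4‑C5, ring B = C5‑C6‑O7‑C8‑C1. Ring A is closed last through O3–C4: the benzylic C2‑OH displaces a primary tosylate (SN2 at CH2, so C2 is retained and its aryl stays endo). Ring B (O7–C8) is closed the same way just before.
- The C1/C2 diol comes from syn‑dihydroxylation of an (E)‑α‑(3,4‑dimethoxybenzylidene)‑γ‑butyrolactone, anti to its β‑CH2OSi group; the lactone is then opened reductively.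
- Key C1–C2 bond: intermolecular aldol addition of the lactone lithium enolate to veratraldehyde, then dehydration.
- The trans‑β,γ‑disubstituted lactone (C5, C6) comes from an Evans syn‑aldol of an N‑pent‑4‑enoyl oxazolidinone with veratraldehyde, reductive auxiliary removal, alkene cleavage and oxidation.
- Ring order: γ‑lactone (temporary ring B) → reductive opening → oxolane ring B → oxolane ring A.

Assumption: the SMILES is read literally as (1R,2R,5S,6R)‑2,6‑bis(3,4‑dimethoxyphenyl)‑3,7‑dioxabicyclo[3.3.0]octan‑1‑ol, cis‑fused, with the C2 aryl endo (trans to OH) and the C6 aryl exo.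

Abbreviations: Ar = 3,4‑dimethoxyphenyl; TBDPS = tert‑butyldiphenylsilyl.

**Step 1**
Reactants: 1 (R)-4-benzyl-1,3-oxazolidin-2-one; 2 pent-4-enoyl chloride
Product: 4 (R)-4-benzyl-3-(pent-4-enoyl)-1,3-oxazolidin-2-one, via N-lithio oxazolidinone 3 (not isolated)
Conditions: n-BuLi, THF, −78 °C; then 2, −78 °C to 0 °C
Reagents that add atoms: none
Why: N‑acylation (nucleophilic acyl substitution) of the lithiated oxazolidinone by the acid chloride is the standard way to load the Evans auxiliary, and no stereocenter is formed.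

**Step 2**
Reactants: 4 (R)-4-benzyl-3-(pent-4-enoyl)-1,3-oxazolidin-2-one; 5 3,4-dimethoxybenzaldehyde
Product: 7 (R)-4-benzyl-3-{(2R)-2-[(R)-(3,4-dimethoxyphenyl)(hydroxy)methyl]pent-4-enoyl}-1,3-oxazolidin-2-one, via boron enolate 6 (not isolated)
Conditions: Bu2BOTf, iPr2NEt, CH2Cl2, −78 to 0 °C; 5, −78 to 0 °C; then pH 7 buffer, MeOH, H2O2, 0 °C
Reagents that add atoms: none
Why: Evans syn‑aldol reaction in which the (Z)‑boron enolate adds through a closed Zimmerman–Traxler chair on the face away from the auxiliary benzyl group, setting the α‑center (R) and the carbinol (R) as the syn pair that become C5 and C6.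

**Step 3**
Reactants: 7 syn‑aldol imide
Product: 8 (1R,2S)-1-(3,4-dimethoxyphenyl)-2-(prop-2-en-1-yl)propane-1,3-diol
Conditions: LiBH4, MeOH (1 equiv), THF, 0 °C
Reagents that add atoms: none
Why: Reductive cleavage of the imide by hydride attack at the exocyclic carbonyl releases the auxiliary and gives the 1,3‑diol without touching the two stereocenters or the alkene.

**Step 4**
Reactants: 8 diol
Product: 9 (1R,2S)-2-[(TBDPS-oxy)methyl]-1-(3,4-dimethoxyphenyl)pent-4-en-1-ol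
Conditions: TBDPSCl (1.05 equiv), imidazole, CH2Cl2, 0 °C to rt
Reagents that add atoms: tert-butyl(chloro)diphenylsilane, CC(C)(C)[Si](Cl)(c1ccccc1)c1ccccc1
Why: Selective silyl ether formation, because the bulky silyl chloride reacts much faster with the primary hydroxyl than with the hindered benzylic one.

**Step 5**
Reactants: 9 silyl ether
Product: 12 (4S,5R)-4-[(TBDPS-oxy)methyl]-5-(3,4-dimethoxyphenyl)oxolan-2-ol (anomer mixture), via triol 10 (not isolated), via hydroxy aldehyde 11 (not isolated)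
Conditions: OsO4 (2 mol%), NaIO4, 2,6-lutidine, dioxane/H2O 3:1, rt
Reagents that add atoms: osmium tetroxide, O=[Os](=O)(=O)=O (oxygen carrier); sodium periodate, [Na+].[O-]I(=O)(=O)=O (terminal oxidant); water, O
Why: Lemieux–Johnson oxidative cleavage turns the terminal alkene into the aldehyde, which closes onto the benzylic hydroxyl as the five‑membered lactol; the new anomeric center is removed in the next step.

**Step 6**
Reactants: 12 lactol
Product: 13 (4S,5R)-4-[(TBDPS-oxy)methyl]-5-(3,4-dimethoxyphenyl)oxolan-2-one (trans lactone)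
Conditions: TEMPO (10 mol%), PhI(OAc)2, CH2Cl2, rt
Reagents that add atoms: none
Why: Oxoammonium (TEMPO) oxidation of a lactol to the γ‑lactone is mild and leaves the silyl ether and the electron‑rich arene alone.

**Step 7**
Reactants: 13 trans lactone; 5 3,4-dimethoxybenzaldehyde
Product: 15 (3S,4S,5R)-4-[(TBDPS-oxy)methyl]-5-(3,4-dimethoxyphenyl)-3-[(3,4-dimethoxyphenyl)(hydroxy)methyl]oxolan-2-one (both carbinol epimers), via lithium enolate 14 (not isolated)
Conditions: LiN(iPr)2 (1.1 equiv), THF, −78 °C; 5, −78 °C; AcOH quench at −78 °C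
Reagents that add atoms: none
Why: Intermolecular aldol addition of the lactone lithium enolate forms the C1–C2 bond, the aldehyde entering anti to the CH2OTBDPS group, while the uncontrolled carbinol center does not matter because both epimers converge in step 8.

**Step 8**
Reactants: 15 aldol adduct (epimer mixture)
Product: 17 (3E,4S,5R)-4-[(TBDPS-oxy)methyl]-3-(3,4-dimethoxybenzylidene)-5-(3,4-dimethoxyphenyl)oxolan-2-one, via mesylate 16 (not isolated)
Conditions: MsCl, Et3N, CH2Cl2, 0 °C; then DBU, 0 °C to rt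
Reagents that add atoms: none
Why: Mesylation followed by E1cB elimination completes the aldol condensation and gives the conjugated E alkene (aryl anti to the lactone carbonyl) from both carbinol epimers, as is usual for α‑arylidene butyrolactones.

**Step 9**
Reactants: 17 (E)-benzylidene lactone
Product: 18 (3S,4S,5R)-4-[(TBDPS-oxy)methyl]-5-(3,4-dimethoxyphenyl)-3-[(R)-(3,4-dimethoxyphenyl)(hydroxy)methyl]-3-hydroxyoxolan-2-one
Conditions: OsO4 (5 mol%), N-methylmorpholine N-oxide, MeSO2NH2, acetone/H2O, rt; Na2SO3 work-up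
Reagents that add atoms: osmium tetroxide, O=[Os](=O)(=O)=O (delivers both oxygens, catalytic); N-methylmorpholine N-oxide, C[N+]1([O-])CCOCC1 (terminal oxygen source); water, O
Why: Upjohn syn‑dihydroxylation in which OsO4 adds to the face opposite the CH2OTBDPS group (held pseudoaxial by allylic 1,3‑strain with the aryl), fixing C1 as the carbinol trans to that group, while suprafacial addition to the E alkene makes the benzylic carbinol R, the configuration that places the C2 aryl endo.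

**Step 10**
Reactants: 18 dihydroxy lactone
Product: 19 (1R,2R,3S,4R)-3-[(TBDPS-oxy)methyl]-1,4-bis(3,4-dimethoxyphenyl)-2-(hydroxymethyl)butane-1,2,4-triol
Conditions: LiBH4 (excess), THF, 0 °C to rt
Reagents that add atoms: none
Why: Hydride reduction of the lactone to the diol converts the carbonyl carbon into the C8 hydroxymethyl group without affecting any stereocenter.

**Step 11**
Reactants: 19 tetraol
Product: 21 (3R,4S,5R)-4-[(TBDPS-oxy)methyl]-5-(3,4-dimethoxyphenyl)-3-[(R)-(3,4-dimethoxyphenyl)(hydroxy)methyl]oxolan-3-ol, via primary tosylate 20 (not isolated)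
Conditions: TsCl (1.2 equiv), pyridine, DMAP (cat.), 0 °C to rt, then 60 °C
Reagents that add atoms: none
Why: Selective sulfonylation of the only primary hydroxyl followed by 5‑exo‑tet Williamson cyclisation by the C6 benzylic hydroxyl forms ring B by SN2 at the CH2 carbon, so C6 is retained and the three‑ and four‑membered alternatives are much slower.

**Step 12**
Reactants: 21 silyl‑protected oxolane diol
Product: 22 (3R,4S,5R)-5-(3,4-dimethoxyphenyl)-3-[(R)-(3,4-dimethoxyphenyl)(hydroxy)methyl]-4-(hydroxymethyl)oxolan-3-ol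
Conditions: Bu4NF, THF, 0 °C to rt
Reagents that add atoms: none
Why: Fluoride‑induced desilylation, driven by the strong Si–F bond, frees the C4 hydroxyl only now that no lactone is left to migrate or fragment.

**Step 13**
Reactants: 22 triol
Product: 24 (1R,2R,5S,6R)-2,6-bis(3,4-dimethoxyphenyl)-3,7-dioxabicyclo[3.3.0]octan-1-ol, via primary tosylate 23 (not isolated)
Conditions: TsCl (1.1 equiv), pyridine, 0 °C to rt, then 40 °C
Reagents that add atoms: none
Why: Selective primary tosylation and 5‑exo‑tet SN2 ring closure by the C2 benzylic hydroxyl forms ring A with retention at C2 (aryl endo), and the cis arrangement of the two arms on ring B enforces the cis ring fusion.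

**Compound list**
1 | (R)-4-benzyl-1,3-oxazolidin-2-one | O=C1N[C@H](Cc2ccccc2)CO1 | starting material
2 | pent-4-enoyl chloride | C=CCCC(=O)Cl | starting material
3 | N-lithio derivative of 1 | [Li]N1C(=O)OC[C@H]1Cc1ccccc1 | intermediate
4 | (R)-4-benzyl-3-(pent-4-enoyl)-1,3-oxazolidin-2-one | C=CCCC(=O)N1C(=O)OC[C@H]1Cc1ccccc1 | intermediate
5 | 3,4-dimethoxybenzaldehyde (veratraldehyde) | COc1ccc(C=O)cc1OC | starting material
6 | (Z)-dibutylboron enolate of 4 | CCCCB(CCCC)O/C(=C\CC=C)N1C(=O)OC[C@H]1Cc1ccccc1 | intermediate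
7 | (R)-4-benzyl-3-{(2R)-2-[(R)-(3,4-dimethoxyphenyl)(hydroxy)methyl]pent-4-enoyl}-1,3-oxazolidin-2-one | C=CC[C@H]([C@@H](O)c1ccc(OC)c(OC)c1)C(=O)N1C(=O)OC[C@H]1Cc1ccccc1 | intermediate
8 | (1R,2S)-1-(3,4-dimethoxyphenyl)-2-(prop-2-en-1-yl)propane-1,3-diol | C=CC[C@H]([C@@H](O)c1ccc(OC)c(OC)c1)CO | intermediate
9 | (1R,2S)-2-[(tert-butyldiphenylsilyloxy)methyl]-1-(3,4-dimethoxyphenyl)pent-4-en-1-ol | C=CC[C@H]([C@@H](O)c1ccc(OC)c(OC)c1)CO[Si](c1ccccc1)(c1ccccc1)C(C)(C)C | intermediate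
10 | (1R,2S)-2-[(tert-butyldiphenylsilyloxy)methyl]-1-(3,4-dimethoxyphenyl)pentane-1,4,5-triol (C4 epimers) | OCC(O)C[C@H]([C@@H](O)c1ccc(OC)c(OC)c1)CO[Si](c1ccccc1)(c1ccccc1)C(C)(C)C | intermediate
11 | (3S,4R)-3-[(tert-butyldiphenylsilyloxy)methyl]-4-(3,4-dimethoxyphenyl)-4-hydroxybutanal | O=CC[C@H]([C@@H](O)c1ccc(OC)c(OC)c1)CO[Si](c1ccccc1)(c1ccccc1)C(C)(C)C | intermediate
12 | (4S,5R)-4-[(tert-butyldiphenylsilyloxy)methyl]-5-(3,4-dimethoxyphenyl)oxolan-2-ol (anomer mixture) | OC1C[C@@H](CO[Si](c2ccccc2)(c2ccccc2)C(C)(C)C)[C@H](c2ccc(OC)c(OC)c2)O1 | intermediate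
13 | (4S,5R)-4-[(tert-butyldiphenylsilyloxy)methyl]-5-(3,4-dimethoxyphenyl)oxolan-2-one | O=C1C[C@@H](CO[Si](c2ccccc2)(c2ccccc2)C(C)(C)C)[C@H](c2ccc(OC)c(OC)c2)O1 | intermediate
14 | lithium enolate of 13 | [Li]OC1=C[C@@H](CO[Si](c2ccccc2)(c2ccccc2)C(C)(C)C)[C@H](c2ccc(OC)c(OC)c2)O1 | intermediate
15 | (3S,4S,5R)-4-[(tert-butyldiphenylsilyloxy)methyl]-5-(3,4-dimethoxyphenyl)-3-[(3,4-dimethoxyphenyl)(hydroxy)methyl]oxolan-2-one (carbinol epimers) | O=C1[C@H](C(O)c2ccc(OC)c(OC)c2)[C@@H](CO[Si](c2ccccc2)(c2ccccc2)C(C)(C)C)[C@H](c2ccc(OC)c(OC)c2)O1 | intermediate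
16 | methanesulfonate of 15 | O=C1[C@H](C(OS(C)(=O)=O)c2ccc(OC)c(OC)c2)[C@@H](CO[Si](c2ccccc2)(c2ccccc2)C(C)(C)C)[C@H](c2ccc(OC)c(OC)c2)O1 | intermediate
17 | (3E,4S,5R)-4-[(tert-butyldiphenylsilyloxy)methyl]-3-(3,4-dimethoxybenzylidene)-5-(3,4-dimethoxyphenyl)oxolan-2-one | O=C1/C(=C/c2ccc(OC)c(OC)c2)[C@@H](CO[Si](c2ccccc2)(c2ccccc2)C(C)(C)C)[C@H](c2ccc(OC)c(OC)c2)O1 | intermediate
18 | (3S,4S,5R)-4-[(tert-butyldiphenylsilyloxy)methyl]-5-(3,4-dimethoxyphenyl)-3-[(R)-(3,4-dimethoxyphenyl)(hydroxy)methyl]-3-hydroxyoxolan-2-one | O=C1[C@@](O)([C@H](O)c2ccc(OC)c(OC)c2)[C@@H](CO[Si](c2ccccc2)(c2ccccc2)C(C)(C)C)[C@H](c2ccc(OC)c(OC)c2)O1 | intermediate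
19 | (1R,2R,3S,4R)-3-[(tert-butyldiphenylsilyloxy)methyl]-1,4-bis(3,4-dimethoxyphenyl)-2-(hydroxymethyl)butane-1,2,4-triol | OC[C@@](O)([C@H](O)c1ccc(OC)c(OC)c1)[C@@H](CO[Si](c1ccccc1)(c1ccccc1)C(C)(C)C)[C@@H](O)c1ccc(OC)c(OC)c1 | intermediate
20 | primary p-toluenesulfonate of 19 (on the C2 hydroxymethyl group) | Cc1ccc(cc1)S(=O)(=O)OC[C@@](O)([C@H](O)c1ccc(OC)c(OC)c1)[C@@H](CO[Si](c1ccccc1)(c1ccccc1)C(C)(C)C)[C@@H](O)c1ccc(OC)c(OC)c1 | intermediate
21 | (3R,4S,5R)-4-[(tert-butyldiphenylsilyloxy)methyl]-5-(3,4-dimethoxyphenyl)-3-[(R)-(3,4-dimethoxyphenyl)(hydroxy)methyl]oxolan-3-ol | O[C@@]1([C@H](O)c2ccc(OC)c(OC)c2)CO[C@@H](c2ccc(OC)c(OC)c2)[C@@H]1CO[Si](c2ccccc2)(c2ccccc2)C(C)(C)C | intermediate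
22 | (3R,4S,5R)-5-(3,4-dimethoxyphenyl)-3-[(R)-(3,4-dimethoxyphenyl)(hydroxy)methyl]-4-(hydroxymethyl)oxolan-3-ol | O[C@@]1([C@H](O)c2ccc(OC)c(OC)c2)CO[C@@H](c2ccc(OC)c(OC)c2)[C@@H]1CO | intermediate
23 | primary p-toluenesulfonate of 22 | O[C@@]1([C@H](O)c2ccc(OC)c(OC)c2)CO[C@@H](c2ccc(OC)c(OC)c2)[C@@H]1COS(=O)(=O)c1ccc(C)cc1 | intermediate
24 | (1R,2R,5S,6R)-2,6-bis(3,4-dimethoxyphenyl)-3,7-dioxabicyclo[3.3.0]octan-1-ol | COc1ccc([C@H]2OC[C@H]3[C@H](c4ccc(OC)c(OC)c4)OC[C@@]23O)cc1OC | target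

**Summary**
Total step count: 13. Longest linear sequence: 13 steps (1 → 24; veratraldehyde 5 enters in steps 2 and 7).

**Steps most likely to fail, with fallbacks**

Step 8 (E‑selective dehydration). The E/Z ratio may be modest, and DBU can move the double bond into the ring. The fallback makes the alkene by olefination and sets out from lactone 13. Its lithium enolate (2.2 equiv LiN(iPr)2, THF, −78 °C) is treated with ClP(O)(OEt)2 and allowed to warm, so the enol phosphate rearranges by a 1,3‑phosphorus shift to diethyl [(4S,5R)-4-[(tert-butyldiphenylsilyloxy)methyl]-5-(3,4-dimethoxyphenyl)-2-oxooxolan-3-yl]phosphonate F1. A Horner–Wadsworth–Emmons reaction of this phosphonate with 5 (LiCl, DBU, MeCN, rt) gives the E alkene and comes back to the route at 17.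

Step 9 (dihydroxylation). The trisubstituted enoate may react slowly, or the C6 aryl may erode the facial selectivity. The fallback installs the tertiary hydroxyl by enolate oxidation and sets out from the aldol mixture 15. Dess–Martin periodinane oxidises both epimers to the keto lactone (3S,4S,5R)-4-[(tert-butyldiphenylsilyloxy)methyl]-3-(3,4-dimethoxybenzoyl)-5-(3,4-dimethoxyphenyl)oxolan-2-one F2. Chelation‑controlled reduction with Zn(BH4)2 (Et2O, −20 °C) gives the single erythro alcohol (3S,4S,5R)-4-[(tert-butyldiphenylsilyloxy)methyl]-5-(3,4-dimethoxyphenyl)-3-[(S)-(3,4-dimethoxyphenyl)(hydroxy)methyl]oxolan-2-one F3. Its dianion (2.2 equiv LiN(iPr)2, THF, −78 °C) is hydroxylated with (camphorsulfonyl)oxaziridine on the face anti to CH2OTBDPS, which gives the diol directly and comes back to the route at 18.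

Step 11 (ring B closure). The tosylate sits on a neopentyl‑type carbon next to a tertiary hydroxyl, so closure may be slow or an epoxide may form. The fallback keeps the lactone ring and removes its carbonyl oxygen reductively; it sets out from 18. TESOTf/2,6‑lutidine gives the bis(triethylsilyl) ether of 18 F4. iBu2AlH (CH2Cl2, −78 °C) reduces it to the corresponding lactol F5. Et3SiH/BF3·OEt2 (CH2Cl2, −78 °C) reduces the oxocarbenium ion to the fully silylated oxolane F6. Bu4NF (THF) then removes all three silyl groups and comes back to the route at triol 22.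

**Further compounds**
F1 | step 8 | diethyl [(4S,5R)-4-[(tert-butyldiphenylsilyloxy)methyl]-5-(3,4-dimethoxyphenyl)-2-oxooxolan-3-yl]phosphonate | O=C1C(P(=O)(OCC)OCC)[C@@H](CO[Si](c2ccccc2)(c2ccccc2)C(C)(C)C)[C@H](c2ccc(OC)c(OC)c2)O1
F2 | step 9 | (3S,4S,5R)-4-[(tert-butyldiphenylsilyloxy)methyl]-3-(3,4-dimethoxybenzoyl)-5-(3,4-dimethoxyphenyl)oxolan-2-one | O=C1[C@H](C(=O)c2ccc(OC)c(OC)c2)[C@@H](CO[Si](c2ccccc2)(c2ccccc2)C(C)(C)C)[C@H](c2ccc(OC)c(OC)c2)O1
F3 | step 9 | (3S,4S,5R)-4-[(tert-butyldiphenylsilyloxy)methyl]-5-(3,4-dimethoxyphenyl)-3-[(S)-(3,4-dimethoxyphenyl)(hydroxy)methyl]oxolan-2-one | O=C1[C@H]([C@H](O)c2ccc(OC)c(OC)c2)[C@@H](CO[Si](c2ccccc2)(c2ccccc2)C(C)(C)C)[C@H](c2ccc(OC)c(OC)c2)O1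
F4 | step 11 | (3S,4S,5R)-4-[(tert-butyldiphenylsilyloxy)methyl]-5-(3,4-dimethoxyphenyl)-3-[(R)-(3,4-dimethoxyphenyl)(triethylsilyloxy)methyl]-3-(triethylsilyloxy)oxolan-2-one | O=C1[C@@](O[Si](CC)(CC)CC)([C@H](O[Si](CC)(CC)CC)c2ccc(OC)c(OC)c2)[C@@H](CO[Si](c2ccccc2)(c2ccccc2)C(C)(C)C)[C@H](c2ccc(OC)c(OC)c2)O1
F5 | step 11 | lactol (oxolan-2-ol, anomer mixture) from reduction of F4 | OC1[C@@](O[Si](CC)(CC)CC)([C@H](O[Si](CC)(CC)CC)c2ccc(OC)c(OC)c2)[C@@H](CO[Si](c2ccccc2)(c2ccccc2)C(C)(C)C)[C@H](c2ccc(OC)c(OC)c2)O1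
F6 | step 11 | tris-silylated oxolane: bis(triethylsilyl) ether of 21 | C1[C@@](O[Si](CC)(CC)CC)([C@H](O[Si](CC)(CC)CC)c2ccc(OC)c(OC)c2)[C@@H](CO[Si](c2ccccc2)(c2ccccc2)C(C)(C)C)[C@H](c2ccc(OC)c(OC)c2)O1
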